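The route rests on cutting the γ-lactone at its alkyl C–O bond (O–C6) together with C7–C11. C6 is allylic to the C4=C5 alkene and next to C7. The lactone atoms O–C6–C7–C11–C12 therefore map onto an (E,E)-1,3-diene (C7=C6–C5=C4) and 2-bromoacrylic acid. One palladium-catalysed heteroannulation joins C11 to C7 and parks the metal on the C4–C6 allyl unit. It then closes the α-methylene lactone by carboxylate attack at C6, setting C6 and C7 under control of C8. Its precursor is an open-chain dienyl dioxolane made from (R)-glyceraldehyde acetonide. A Nozaki–Hiyama–Kishi reaction (C9–C10) closes the ten-membered ring last.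

Key step: step 4

Remark on the chemistry: germacrane numbering is used throughout (ring carbons C1–C10; C11, C12, C13 = lactone α-carbon, carbonyl and exocyclic methylene; C14 = ester carbonyl on C10; C15 = methyl on C4). Silyl ether 3 is taken as a catalogue compound. The C7 descriptor reads R in 13 and 14 only because the CIP priorities change.

Step 1
Reactants: 1 (R)-2,2-dimethyl-1,3-dioxolane-4-carbaldehyde
Product: 2 (S)-2,2-dimethyl-4-vinyl-1,3-dioxolane
Conditions: MePPh3Br, KOtBu, THF, 0 °C; then 1, 0 °C to rt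
Reagents that add atoms: methyltriphenylphosphonium bromide, C[P+](c1ccccc1)(c1ccccc1)c1ccccc1.[Br-]
Why: Wittig methylenation with the non-stabilised ylide is fast at low temperature, so the α-alkoxy stereocentre (future C8) is carried over unchanged and no new stereocentre arises.

Step 2
Reactants: 3 tert-butyldimethyl(pent-4-yn-1-yloxy)silane
Product: 5 (E)-tert-butyl[(5-iodo-4-methylpent-4-en-1-yl)oxy]dimethylsilane, via alkenyl(dimethyl)alane 4 (not isolated)
Conditions: AlMe3, Cp2ZrCl2 (25 mol %), CH2Cl2, 0 °C to rt; then I2, THF, −30 °C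
Reagents that add atoms: trimethylaluminium, C[Al](C)C; iodine, II
Why: Negishi zirconium-catalysed carboalumination adds methyl and aluminium syn across the terminal alkyne with methyl on the internal carbon, and iodinolysis with retention fixes the E geometry of the future C4=C5 alkene.

Step 3
Reactants: 5 (E)-tert-butyl[(5-iodo-4-methylpent-4-en-1-yl)oxy]dimethylsilane; 2 (S)-2,2-dimethyl-4-vinyl-1,3-dioxolane
Product: 6 (S)-4-[(1E,3E)-7-(tert-butyldimethylsilyloxy)-4-methylhepta-1,3-dien-1-yl]-2,2-dimethyl-1,3-dioxolane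
Conditions: Pd(OAc)2 (5 mol %), AgOAc, DMF, rt to 45 °C, dark
Reagents that add atoms: none
Why: Heck vinylation under Jeffery silver-salt conditions couples the alkenyl iodide with retention at the terminal vinyl carbon, β-hydride elimination gives the E C6=C7 alkene, silver suppresses migration toward C8, and no stereocentre is formed.

Step 4
Reactants: 6 (S)-4-[(1E,3E)-7-(tert-butyldimethylsilyloxy)-4-methylhepta-1,3-dien-1-yl]-2,2-dimethyl-1,3-dioxolane; 7 2-bromoacrylic acid
Product: 9 (4S,5R)-5-[(1E)-5-(tert-butyldimethylsilyloxy)-2-methylpent-1-en-1-yl]-4-[(4S)-2,2-dimethyl-1,3-dioxolan-4-yl]-3-methylideneoxolan-2-one, via oxapalladacycle 8 (not isolated)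
Conditions: 7 (slow addition), Pd(OAc)2 (10 mol %), PPh3 (20 mol %), Ag2CO3, BHT (trace), DMF, 70 °C
Reagents that add atoms: none
Why: Zerovalent palladium inserts into the C–Br bond of 7, the alkenylpalladium carboxylate adds syn across C6=C7 so that C11 bonds to C7 and the metal sits on C6 as terminus of a C4–C5–C6 allyl unit (oxapalladacycle 8), and C–O bond formation between the bound carboxylate oxygen and C6 releases 9 and zerovalent palladium. The closest known reaction type is the Larock heteroannulation of 1,3-dienes by 2-haloacrylic acids. The lactone closes in the 5-exo mode at allyl terminus C6 by ring contraction of the six-membered palladacycle, whereas closure at the tertiary terminus C4 would need a seven-membered ring. C7 is controlled by C8, because the alkenylpalladium should approach the C6=C7 face anti to the allylic C8–O bond of the dioxolane (inside-alkoxy or hydrogen-eclipsed conformer), which gives 7S. C6 is controlled by C7 and by the E geometry of C6=C7, because syn carbopalladation followed by inner-sphere C–O reductive elimination, favoured by the halide-free silver conditions, is a net syn addition that gives the trans 6R lactone, and any cis lactone can re-ionise and drain to the more stable trans isomer. The step needs regioselectivity for C7 over C4, which the less substituted diene terminus secures, retention of the E C4=C5 geometry, which holds because isomerisation would have to pass through a tertiary C4-bound palladium species, and chemoselectivity over the new exocyclic methylene, which slow addition of 7 supports.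

Step 5
Reactants: 9 (4S,5R)-5-[(1E)-5-(tert-butyldimethylsilyloxy)-2-methylpent-1-en-1-yl]-4-[(4S)-2,2-dimethyl-1,3-dioxolan-4-yl]-3-methylideneoxolan-2-one
Product: 10 (4S,5R)-4-[(4S)-2,2-dimethyl-1,3-dioxolan-4-yl]-5-[(1E)-5-hydroxy-2-methylpent-1-en-1-yl]-3-methylideneoxolan-2-one
Conditions: HF·pyridine, pyridine, THF, 0 °C to rt
Reagents that add atoms: none
Why: Fluoride-mediated desilylation in a pyridine-buffered medium removes the primary silyl ether while the acetonide and the base-sensitive α-methylene lactone should survive, and no stereocentre is touched.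

Step 6
Reactants: 10 (4S,5R)-4-[(4S)-2,2-dimethyl-1,3-dioxolan-4-yl]-5-[(1E)-5-hydroxy-2-methylpent-1-en-1-yl]-3-methylideneoxolan-2-one
Product: 11 (4E)-5-{(2R,3S)-3-[(4S)-2,2-dimethyl-1,3-dioxolan-4-yl]-4-methylidene-5-oxooxolan-2-yl}-4-methylpent-4-enal
Conditions: Dess–Martin periodinane, CH2Cl2, 0 °C to rt
Reagents that add atoms: none
Why: Dess–Martin oxidation stops at the C1 aldehyde under near-neutral conditions that leave the alkenes, the lactone and the acetonide alone.

Step 7
Reactants: 11 (4E)-5-{(2R,3S)-3-[(4S)-2,2-dimethyl-1,3-dioxolan-4-yl]-4-methylidene-5-oxooxolan-2-yl}-4-methylpent-4-enal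
Product: 12 methyl (2Z,6E)-7-{(2R,3S)-3-[(4S)-2,2-dimethyl-1,3-dioxolan-4-yl]-4-methylidene-5-oxooxolan-2-yl}-2-iodo-6-methylhepta-2,6-dienoate
Conditions: Ph3P=CHCO2Me, NIS, CH2Cl2, −20 °C; then 11, −20 °C to rt
Reagents that add atoms: methyl (triphenylphosphoranylidene)acetate, COC(=O)C=P(c1ccccc1)(c1ccccc1)c1ccccc1; N-iodosuccinimide, O=C1CCC(=O)N1I
Why: Wittig olefination with the stabilised α-iodo ylide made in the flask places the alkyl chain trans to the ester, so the Z iodoalkene already has the C1=C10 geometry of the target (iodine holds the place of C9).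

Step 8
Reactants: 12 methyl (2Z,6E)-7-{(2R,3S)-3-[(4S)-2,2-dimethyl-1,3-dioxolan-4-yl]-4-methylidene-5-oxooxolan-2-yl}-2-iodo-6-methylhepta-2,6-dienoate
Product: 13 methyl (2Z,6E)-7-{(2R,3R)-3-[(1S)-1,2-dihydroxyethyl]-4-methylidene-5-oxooxolan-2-yl}-2-iodo-6-methylhepta-2,6-dienoate
Conditions: AcOH/H2O/THF, 45 °C
Reagents that add atoms: none
Why: Acid-catalysed acetal hydrolysis frees the C8,C9-diol without touching a stereocentre, and acyl shift to O8 is not expected because the trans-disubstituted 12,6-lactone is more stable than the cis-disubstituted 12,8-isomer.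

Step 9
Reactants: 13 methyl (2Z,6E)-7-{(2R,3R)-3-[(1S)-1,2-dihydroxyethyl]-4-methylidene-5-oxooxolan-2-yl}-2-iodo-6-methylhepta-2,6-dienoate
Product: 14 methyl (2Z,6E)-7-{(2R,3R)-3-[(1S)-1-hydroxy-2-(triethylsilyloxy)ethyl]-4-methylidene-5-oxooxolan-2-yl}-2-iodo-6-methylhepta-2,6-dienoate
Conditions: TESCl (1 equiv), imidazole, CH2Cl2, −40 °C
Reagents that add atoms: chlorotriethylsilane, CC[Si](Cl)(CC)CC
Why: Silylation at low temperature discriminates the primary C9 hydroxyl from the hindered secondary C8 hydroxyl on steric grounds.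

Step 10
Reactants: 14 methyl (2Z,6E)-7-{(2R,3R)-3-[(1S)-1-hydroxy-2-(triethylsilyloxy)ethyl]-4-methylidene-5-oxooxolan-2-yl}-2-iodo-6-methylhepta-2,6-dienoate
Product: 15 methyl (2Z,6E)-2-iodo-7-{(2R,3S)-3-[(1S)-1-(methacryloyloxy)-2-(triethylsilyloxy)ethyl]-4-methylidene-5-oxooxolan-2-yl}-6-methylhepta-2,6-dienoate
Conditions: methacrylic anhydride, Et3N, DMAP (cat.), CH2Cl2, 0 °C to rt
Reagents that add atoms: methacrylic anhydride, C=C(C)C(=O)OC(=O)C(C)=C
Why: DMAP-catalysed acyl transfer esterifies the only free hydroxyl with retention at C8.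

Step 11
Reactants: 15 methyl (2Z,6E)-2-iodo-7-{(2R,3S)-3-[(1S)-1-(methacryloyloxy)-2-(triethylsilyloxy)ethyl]-4-methylidene-5-oxooxolan-2-yl}-6-methylhepta-2,6-dienoate
Product: 17 methyl (2Z,6E)-2-iodo-7-{(2R,3S)-3-[(1S)-1-(methacryloyloxy)-2-oxoethyl]-4-methylidene-5-oxooxolan-2-yl}-6-methylhepta-2,6-dienoate, via alkoxysulfonium chloride 16 (not isolated)
Conditions: (COCl)2, DMSO, CH2Cl2, −78 to −40 °C; then Et3N, −78 to 0 °C
Reagents that add atoms: none
Why: Under Swern conditions a primary triethylsilyl ether is cleaved by the chlorosulfonium salt to alkoxysulfonium salt 16, which collapses to the C9 aldehyde on addition of Et3N, and the low temperature protects the α-acyloxy centre C8 from epimerisation.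

Step 12
Reactants: 17 methyl (2Z,6E)-2-iodo-7-{(2R,3S)-3-[(1S)-1-(methacryloyloxy)-2-oxoethyl]-4-methylidene-5-oxooxolan-2-yl}-6-methylhepta-2,6-dienoate
Product: 18 methyl (6R,7S,8S,9S)-9-hydroxy-8-(methacryloyloxy)germacra-1(10),4,11(13)-trien-12,6-olid-14-oate (E C4=C5; C1=C10 with C2 cis to C9)
Conditions: CrCl2 (10 equiv), NiCl2 (0.1 equiv), DMSO, 2 mM, rt; aqueous work-up
Reagents that add atoms: none
Why: In the Nozaki–Hiyama–Kishi coupling zerovalent nickel inserts into the C–I bond, transmetalation gives an alkenyl species of trivalent chromium that adds only to the aldehyde with retention of the ring-cis C1=C10 geometry, and C9 should become 9S because in the ring-forming transition state the chromium-bound aldehyde oxygen and the C8 methacrylate both point to the outside of the nascent ten-membered ring and so end up trans on it.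

Compound list
1 | (R)-2,2-dimethyl-1,3-dioxolane-4-carbaldehyde | O=C[C@H]1COC(C)(C)O1 | starting material
2 | (S)-2,2-dimethyl-4-vinyl-1,3-dioxolane | C=C[C@H]1COC(C)(C)O1 | intermediate
3 | tert-butyldimethyl(pent-4-yn-1-yloxy)silane | C#CCCCO[Si](C)(C)C(C)(C)C | starting material
4 | (E)-[5-(tert-butyldimethylsilyloxy)-2-methylpent-1-en-1-yl]dimethylalane | C[Al](C)/C=C(\C)CCCO[Si](C)(C)C(C)(C)C | intermediate
5 | (E)-tert-butyl[(5-iodo-4-methylpent-4-en-1-yl)oxy]dimethylsilane | I/C=C(\C)CCCO[Si](C)(C)C(C)(C)C | intermediate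
6 | (S)-4-[(1E,3E)-7-(tert-butyldimethylsilyloxy)-4-methylhepta-1,3-dien-1-yl]-2,2-dimethyl-1,3-dioxolane | CC(C)(C)[Si](C)(C)OCCC/C(C)=C/C=C/[C@H]1COC(C)(C)O1 | intermediate
7 | 2-bromoacrylic acid | C=C(Br)C(=O)O | starting material
8 | six-membered oxapalladacycle, palladium bound to C6 and to the C12 carboxylate oxygen, other ligands omitted | C=C1C(=O)O[Pd][C@H](/C=C(\C)CCCO[Si](C)(C)C(C)(C)C)[C@H]1[C@H]2COC(C)(C)O2 | intermediate
9 | (4S,5R)-5-[(1E)-5-(tert-butyldimethylsilyloxy)-2-methylpent-1-en-1-yl]-4-[(4S)-2,2-dimethyl-1,3-dioxolan-4-yl]-3-methylideneoxolan-2-one (6R,7S,8S) | C=C1C(=O)O[C@H](/C=C(\C)CCCO[Si](C)(C)C(C)(C)C)[C@H]1[C@H]2COC(C)(C)O2 | intermediate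
10 | (4S,5R)-4-[(4S)-2,2-dimethyl-1,3-dioxolan-4-yl]-5-[(1E)-5-hydroxy-2-methylpent-1-en-1-yl]-3-methylideneoxolan-2-one | C=C1C(=O)O[C@H](/C=C(\C)CCCO)[C@H]1[C@H]2COC(C)(C)O2 | intermediate
11 | (4E)-5-{(2R,3S)-3-[(4S)-2,2-dimethyl-1,3-dioxolan-4-yl]-4-methylidene-5-oxooxolan-2-yl}-4-methylpent-4-enal | C=C1C(=O)O[C@H](/C=C(\C)CCC=O)[C@H]1[C@H]2COC(C)(C)O2 | intermediate
12 | methyl (2Z,6E)-7-{(2R,3S)-3-[(4S)-2,2-dimethyl-1,3-dioxolan-4-yl]-4-methylidene-5-oxooxolan-2-yl}-2-iodo-6-methylhepta-2,6-dienoate | C=C1C(=O)O[C@H](/C=C(\C)CC/C=C(\I)C(=O)OC)[C@H]1[C@H]2COC(C)(C)O2 | intermediate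
13 | methyl (2Z,6E)-7-{(2R,3R)-3-[(1S)-1,2-dihydroxyethyl]-4-methylidene-5-oxooxolan-2-yl}-2-iodo-6-methylhepta-2,6-dienoate | C=C1C(=O)O[C@H](/C=C(\C)CC/C=C(\I)C(=O)OC)[C@H]1[C@H](O)CO | intermediate
14 | methyl (2Z,6E)-7-{(2R,3R)-3-[(1S)-1-hydroxy-2-(triethylsilyloxy)ethyl]-4-methylidene-5-oxooxolan-2-yl}-2-iodo-6-methylhepta-2,6-dienoate | C=C1C(=O)O[C@H](/C=C(\C)CC/C=C(\I)C(=O)OC)[C@H]1[C@H](O)CO[Si](CC)(CC)CC | intermediate
15 | methyl (2Z,6E)-2-iodo-7-{(2R,3S)-3-[(1S)-1-(methacryloyloxy)-2-(triethylsilyloxy)ethyl]-4-methylidene-5-oxooxolan-2-yl}-6-methylhepta-2,6-dienoate | C=C1C(=O)O[C@H](/C=C(\C)CC/C=C(\I)C(=O)OC)[C@H]1[C@H](OC(=O)C(C)=C)CO[Si](CC)(CC)CC | intermediate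
16 | dimethyl(alkoxy)sulfonium chloride at O9 of the desilylated form of 15 | C=C1C(=O)O[C@H](/C=C(\C)CC/C=C(\I)C(=O)OC)[C@H]1[C@H](OC(=O)C(C)=C)CO[S+](C)C.[Cl-] | intermediate
17 | methyl (2Z,6E)-2-iodo-7-{(2R,3S)-3-[(1S)-1-(methacryloyloxy)-2-oxoethyl]-4-methylidene-5-oxooxolan-2-yl}-6-methylhepta-2,6-dienoate | C=C1C(=O)O[C@H](/C=C(\C)CC/C=C(\I)C(=O)OC)[C@H]1[C@H](OC(=O)C(C)=C)C=O | intermediate
18 | methyl (6R,7S,8S,9S)-9-hydroxy-8-(methacryloyloxy)germacra-1(10),4,11(13)-trien-12,6-olid-14-oate | C=C(C)C(=O)O[C@H]1[C@H]2C(=C)C(=O)O[C@@H]2/C=C(\C)CC/C=C(/C(=O)OC)[C@@H]1O | target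

Total step count: 12. Longest linear sequence: 11 steps (steps 2 to 12, from 3 to 18).

Steps most likely to fail

1. Step 4.
- What may go wrong: insertion into an internal, trisubstituted diene may be slow, so that self-coupling or polymerisation of the bromoacrylate takes over. The dioxolane may also give poor facial selectivity at C7.
- The fallback sets out from 5 and 1 and comes back at 9. It still makes O–C6 by ring closure, now by displacement.
- Iodine–lithium exchange on 5 (t-BuLi, Et2O, −78 °C) and formylation with DMF would give (E)-6-(tert-butyldimethylsilyloxy)-3-methylhex-2-enal F1.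
- In parallel, a Morita–Baylis–Hillman reaction of 1 with tert-butyl acrylate (DABCO) would give tert-butyl 2-{[(4R)-2,2-dimethyl-1,3-dioxolan-4-yl](hydroxy)methyl}acrylate F2.
- NBS/Me2S would convert F2 with allylic transposition into tert-butyl (Z)-2-(bromomethyl)-3-[(4S)-2,2-dimethyl-1,3-dioxolan-4-yl]acrylate F3.
- An indium-mediated Barbier coupling of F3 and F1 (indium powder, THF/H2O) should pass through a chair transition state of the Z allylindium, held on the O8 face by internal coordination. It should give tert-butyl (3S,4S,5E)-9-(tert-butyldimethylsilyloxy)-3-[(4S)-2,2-dimethyl-1,3-dioxolan-4-yl]-4-hydroxy-6-methyl-2-methylidenenon-5-enoate F4, the 6,7-syn adduct with C6 epimeric to 9.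
- Activation with Ms2O/Et3N (CH2Cl2, −20 °C to rt) lets the ester carbonyl oxygen displace the allylic mesylate at C6 with inversion and loss of the tert-butyl group, giving 9.

2. Step 12.
- What may go wrong: addition may take the other face of the aldehyde, because the open-chain Felkin–Anh preference of an α-acyloxy aldehyde opposes the ring-controlled one.

3. Step 3.
- What may go wrong: β-hydride elimination toward C8 or migration of the new double bond may erode the diene or its E geometry.
- The fallback sets out from 1 and 5 and comes back at 6. It replaces the Heck reaction by a stereospecific cross-coupling of two preformed alkenyl partners.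
- Ohira–Bestmann homologation of 1 (dimethyl 1-diazo-2-oxopropylphosphonate, K2CO3, MeOH) would give (S)-4-ethynyl-2,2-dimethyl-1,3-dioxolane F5.
- Hydroboration with pinacolborane (Cp2Zr(H)Cl cat., Et3N cat., 60 °C) would give (E)-2-{2-[(4S)-2,2-dimethyl-1,3-dioxolan-4-yl]vinyl}-4,4,5,5-tetramethyl-1,3,2-dioxaborolane F6.
- Suzuki–Miyaura coupling of F6 and 5 (Pd(PPh3)4, K3PO4, THF/H2O) would give 6 with retention at both alkenes.

Further compounds
F1 | step 4 | (E)-6-(tert-butyldimethylsilyloxy)-3-methylhex-2-enal | O=C/C=C(\C)CCCO[Si](C)(C)C(C)(C)C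
F2 | step 4 | tert-butyl 2-{[(4R)-2,2-dimethyl-1,3-dioxolan-4-yl](hydroxy)methyl}acrylate (both carbinol epimers) | C=C(C(=O)OC(C)(C)C)C(O)[C@H]1COC(C)(C)O1
F3 | step 4 | tert-butyl (Z)-2-(bromomethyl)-3-[(4S)-2,2-dimethyl-1,3-dioxolan-4-yl]acrylate | BrC/C(C(=O)OC(C)(C)C)=C\[C@H]1COC(C)(C)O1
F4 | step 4 | tert-butyl (3S,4S,5E)-9-(tert-butyldimethylsilyloxy)-3-[(4S)-2,2-dimethyl-1,3-dioxolan-4-yl]-4-hydroxy-6-methyl-2-methylidenenon-5-enoate | C=C(C(=O)OC(C)(C)C)[C@H]([C@H]1COC(C)(C)O1)[C@@H](O)/C=C(\C)CCCO[Si](C)(C)C(C)(C)C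
F5 | step 3 | (S)-4-ethynyl-2,2-dimethyl-1,3-dioxolane | C#C[C@H]1COC(C)(C)O1
F6 | step 3 | (E)-2-{2-[(4S)-2,2-dimethyl-1,3-dioxolan-4-yl]vinyl}-4,4,5,5-tetramethyl-1,3,2-dioxaborolane | CC1(C)OB(/C=C/[C@H]2COC(C)(C)O2)OC1(C)C
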